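**Retrosynthetic overview**
1. Ring numbering: C1 (quaternary carbon), C2=C3, C4 (O-senecioate), C5 (tertiary OH, Me), C6=C7, C8 (C=O), C9 (CH2OH)=C10, C11 (CH2). The route rests on the run C4(O)–C5(O)–cis-C6=C7–C8(=O) of the eleven-membered ring, which is the oxidation pattern of a 2-furyl carbinol (furan carbons C5–C8, carbinol carbon C4).
2. Target ⇐ closure of the eleven-membered ring at C8–C9 (CrCl2/NiCl2 coupling of a cis-enal with a (Z)-iodoalkene), then C8 oxidation and desilylation.
3. Open chain ⇐ six-membered pyranone lactol: catalyst-controlled 2,6-cis anomeric ester, MeMgBr at C5, Lindlar reduction of C2≡C3, ester removal and reductive opening of the lactol, C4 esterification, C10 acetal converted into the C9 iodoalkene.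
4. Pyranone lactol ⇐ (R)-2-furyl propargylic carbinol by vanadium/hydroperoxide ring expansion; carbinol ⇐ furfural + C1 alkyne (from geraniol by Sharpless epoxidation and epoxy silyl ether rearrangement).
5. Ring order: pyranone ring (step 10, temporary, opened in step 15), then the eleven-membered carbocycle (step 25).

Key step: step 10

Assumption 1: the target is taken as the open γ-hydroxy cis-enone as drawn; a transannular hemiketal between the C5 hydroxyl and C8 would be the same compound in equilibrium.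
Assumption 2: in step 9 the ligand is written as (R,R)-ProPhenol for Re-face delivery; the sense is to be checked on the first run (Mosher ester of 12) and the (S,S) ligand is used if it is opposite.
Assumption 3: in step 11 (S)-benzotetramisole is written for the catalyst that acylates the 2,6-cis lactol anomer; the anomeric configuration of 15 is to be checked on the first run (NOE between H4 and H8) and (R)-benzotetramisole is used if the 2,6-trans ester predominates.
Remark: open-chain intermediates are described with the ring numbering of the target (C1–C11).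

**Step 1**
Reactants: 1 geraniol
Product: 2 (2S,3S)-2,3-epoxygeraniol
Conditions: Ti(OiPr)4 (5 mol %), L-(+)-diethyl tartrate (6 mol %), tBuOOH, 4 Å MS, CH2Cl2, −20 °C
Reagents that add atoms: tert-butyl hydroperoxide, CC(C)(C)OO
Why: Sharpless asymmetric epoxidation of an (E)-allylic alcohol; the titanium–L-(+)-tartrate complex delivers oxygen to one face and sets C2 and C3 as (2S,3S), the remote trisubstituted alkene being left alone.

**Step 2**
Reactants: 2 (2S,3S)-2,3-epoxygeraniol
Product: 3 (2S,3S)-2,3-epoxygeranyl tert-butyldimethylsilyl ether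
Conditions: TBSCl, imidazole, DMF, 0 °C to rt
Reagents that add atoms: tert-butyldimethylsilyl chloride, CC(C)(C)[Si](C)(C)Cl
Why: Standard silylation of a primary alcohol gives the epoxy silyl ether needed for the rearrangement.

**Step 3**
Reactants: 3 (2S,3S)-2,3-epoxygeranyl tert-butyldimethylsilyl ether
Product: 4 (S)-2-[(tert-butyldimethylsilyloxy)methyl]-2,6-dimethylhept-5-enal
Conditions: MeAl(OAr)2 (Ar = 4-bromo-2,6-di-tert-butylphenyl, 20 mol %), CH2Cl2, −78 to −20 °C
Reagents that add atoms: none
Why: Lewis acid-promoted epoxy silyl ether rearrangement (semipinacol type): the tertiary C–O bond ionises and the silyloxymethyl group migrates anti to it, so the epoxide configuration is transferred with inversion to the new quaternary carbon (future C1, S).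

**Step 4**
Reactants: 4 (S)-2-[(tert-butyldimethylsilyloxy)methyl]-2,6-dimethylhept-5-enal
Product: 5 (R)-tert-butyl[(2-ethynyl-2,6-dimethylhept-5-en-1-yl)oxy]dimethylsilane
Conditions: dimethyl (1-diazo-2-oxopropyl)phosphonate, K2CO3, MeOH, 0 °C to rt
Reagents that add atoms: dimethyl (1-diazo-2-oxopropyl)phosphonate, CC(=O)C(=[N+]=[N-])P(=O)(OC)OC
Why: Ohira–Bestmann alkynylation adds C3; the aldehyde has no α-hydrogen, so the quaternary centre cannot epimerise (the descriptor changes to R only through priorities).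

**Step 5**
Reactants: 5 (R)-tert-butyl[(2-ethynyl-2,6-dimethylhept-5-en-1-yl)oxy]dimethylsilane
Product: 6 (R)-2-ethynyl-2,6-dimethylhept-5-en-1-ol
Conditions: Bu4NF, THF, 0 °C to rt
Reagents that add atoms: none
Why: Fluoride desilylation of a primary silyl ether; alkyne and alkene are inert.

**Step 6**
Reactants: 6 (R)-2-ethynyl-2,6-dimethylhept-5-en-1-ol
Product: 7 (R)-2-ethynyl-2,6-dimethylhept-5-enal
Conditions: Dess–Martin periodinane, NaHCO3, CH2Cl2, 0 °C to rt
Reagents that add atoms: none
Why: Dess–Martin oxidation of a neopentyl alcohol to a non-enolisable aldehyde (C11).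

**Step 7**
Reactants: 7 (R)-2-ethynyl-2,6-dimethylhept-5-enal
Product: 8 (S)-3-(2-methoxyvinyl)-3,7-dimethyloct-6-en-1-yne (E/Z mixture)
Conditions: Ph3P(CH2OMe)Cl, KOtBu, THF, 0 °C
Reagents that add atoms: (methoxymethyl)triphenylphosphonium chloride, COC[P+](c1ccccc1)(c1ccccc1)c1ccccc1.[Cl-]
Why: Wittig methoxymethylenation adds C10; the ylide is not basic enough to consume the alkyne C–H and the enol ether geometry is of no consequence.

**Step 8**
Reactants: 8 (S)-3-(2-methoxyvinyl)-3,7-dimethyloct-6-en-1-yne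
Product: 9 (S)-3-(2,2-dimethoxyethyl)-3,7-dimethyloct-6-en-1-yne
Conditions: MeOH, PPTS (cat.), rt
Reagents that add atoms: methanol, CO
Why: Acid-catalysed addition of methanol to the enol ether gives the dimethyl acetal (C10 at the aldehyde level) under conditions too mild for the trisubstituted alkene.

**Step 9**
Reactants: 9 (S)-3-(2,2-dimethoxyethyl)-3,7-dimethyloct-6-en-1-yne; 10 furfural
Product: 12 (1R,4S)-4-(2,2-dimethoxyethyl)-1-(furan-2-yl)-4,8-dimethylnon-7-en-2-yn-1-ol, via methylzinc acetylide 11 (not isolated)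
Conditions: Me2Zn, (R,R)-ProPhenol (10 mol %), Ph3P=O (20 mol %), toluene, 0 to 4 °C; 9 in excess, recovered
Reagents that add atoms: none
Why: Catalytic asymmetric alkynylation of an aldehyde by a dinuclear zinc–amino alcohol complex; the chiral pocket delivers the alkynyl group to the Re face of furfural and sets C4 as R, the quaternary C1 being too remote to interfere.

**Step 10**
Reactants: 12 (1R,4S)-4-(2,2-dimethoxyethyl)-1-(furan-2-yl)-4,8-dimethylnon-7-en-2-yn-1-ol
Product: 14 (2R)-2-[(3S)-3-(2,2-dimethoxyethyl)-3,7-dimethyloct-6-en-1-ynyl]-6-hydroxy-2H-pyran-3(6H)-one (anomeric mixture), via cis-keto-aldehyde 13 (not isolated)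
Conditions: VO(acac)2 (5 mol %), tBuOOH (1.5 equiv, decane), CH2Cl2, 0 °C to rt
Reagents that add atoms: tert-butyl hydroperoxide, CC(C)(C)OO
Why: Coordination of the C4 hydroxyl to the oxovanadium catalyst places the activated peroxide over the neighbouring C5=C6 bond of the furan, which is epoxidised (new C5–O bond) and collapses by ring opening to keto-aldehyde 13; its C6=C7 bond keeps the cis geometry imposed by the former five-membered ring. Hemiacetal formation between the C4 hydroxyl and the C8 aldehyde (new C8–O bond, 6-exo-trig) then gives the six-membered pyranone. The closest known reaction is the Achmatowicz rearrangement of 2-furyl carbinols run with VO(acac)2 and an alkyl hydroperoxide. No stereocentre is set under control: C4 is carried through unchanged and the anomeric carbon C8 forms as an equilibrating mixture. The step must oxidise only the furan, not the trisubstituted alkene, the alkyne, the acetal or the carbinol itself; the directing hydroxyl sits next to the furan, the most easily oxidised π-system present, while the alkene is remote and undirected and alkynes do not react with this reagent.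

**Step 11**
Reactants: 14 pyranone lactol (anomeric mixture)
Product: 15 (2S,6R)-6-[(3S)-3-(2,2-dimethoxyethyl)-3,7-dimethyloct-6-en-1-ynyl]-5-oxo-5,6-dihydro-2H-pyran-2-yl 2-methylpropanoate (2,6-cis anomer)
Conditions: (iPrCO)2O (1.5 equiv), (S)-benzotetramisole [(S)-2-phenyl-2,3-dihydroimidazo[2,1-b][1,3]benzothiazole, 5 mol %], iPr2NEt, Na2SO4, CHCl3, 0 °C
Reagents that add atoms: 2-methylpropanoic anhydride, CC(C)C(=O)OC(=O)C(C)C
Why: Dynamic kinetic diastereoselective acylation of a lactol by a chiral isothiourea acyl-transfer catalyst: the anomers of 14 interconvert through the open keto-aldehyde while the N-acyl isothiouronium ion acylates the 2,6-cis anomer much faster, so the whole mixture should converge on the 2,6-cis ester with C8 fixed by the catalyst.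

**Step 12**
Reactants: 15 2,6-cis anomeric ester
Product: 16 (2S,5R,6R)-6-[(3S)-3-(2,2-dimethoxyethyl)-3,7-dimethyloct-6-en-1-ynyl]-5-hydroxy-5-methyl-5,6-dihydro-2H-pyran-2-yl 2-methylpropanoate
Conditions: MeMgBr (1.2 equiv), CeCl3 (1.5 equiv), THF, −78 °C; AcOH quench at −78 °C
Reagents that add atoms: methylmagnesium bromide, C[Mg]Br
Why: 1,2-Addition of the organocerium reagent to the enone carbonyl: in 15 the C4 alkynyl group and the C8 acyloxy group lie on the same face of the ring, so methyl should enter from the opposite face and set C5 as R (hydroxyl cis to the alkynyl group), while the weakly basic cerium reagent at −78 °C suppresses enolisation at C4 and should consume the ketone well before the branched ester.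

**Step 13**
Reactants: 16 tertiary propargylic pyranol
Product: 17 (2S,5R,6R)-6-[(1Z,3S)-3-(2,2-dimethoxyethyl)-3,7-dimethylocta-1,6-dienyl]-5-hydroxy-5-methyl-5,6-dihydro-2H-pyran-2-yl 2-methylpropanoate
Conditions: H2 (1 atm), Pd/CaCO3–Pb(OAc)2 (Lindlar catalyst), quinoline, EtOAc, rt
Reagents that add atoms: none
Why: Lindlar semihydrogenation delivers H2 syn to the alkyne and gives the cis C2=C3 alkene; the poisoned catalyst should not reduce the ring alkene or the trisubstituted alkene, nor cleave the allylic anomeric ester.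

**Step 14**
Reactants: 17 cis-alkenyl anomeric ester
Product: 18 (2R,3R)-2-[(1Z,3S)-3-(2,2-dimethoxyethyl)-3,7-dimethylocta-1,6-dienyl]-3-methyl-3,6-dihydro-2H-pyran-3,6-diol (anomeric mixture)
Conditions: K2CO3 (0.2 equiv), MeOH, 0 °C
Reagents that add atoms: none
Why: Base-catalysed transesterification: an anomeric ester is acylal-like and is methanolysed far faster than an ordinary ester, so the lactol is freed without exposing the tertiary allylic alcohol or the acetal to acid.

**Step 15**
Reactants: 18 lactol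
Product: 19 (2Z,4R,5R,6Z,8S)-8-(2,2-dimethoxyethyl)-4,8,12-trimethyltrideca-2,6,11-triene-1,4,5-triol (C4, C5 and C8 hydroxyls in target numbering)
Conditions: NaBH4, EtOH, 0 °C
Reagents that add atoms: none
Why: Borohydride reduction of a lactol through its open hydroxy-enal form; 1,2-reduction of the aldehyde opens the pyran for good and keeps the cis C6=C7 geometry.

**Step 16**
Reactants: 19 triol
Product: 20 C8-O-triethylsilyl ether of 19 (C4 and C5 hydroxyls free)
Conditions: Et3SiCl (1.05 equiv), imidazole, CH2Cl2, −78 °C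
Reagents that add atoms: chlorotriethylsilane, CC[Si](CC)(CC)Cl
Why: Selective silylation of the primary allylic hydroxyl over the hindered secondary and tertiary ones at low temperature.

**Step 17**
Reactants: 20 C8 silyl ether diol
Product: 21 C4 3-methylbut-2-enoate (senecioate) of 20 with the C5 hydroxyl free
Conditions: 3-methylbut-2-enoic acid, DCC, DMAP, CH2Cl2, 0 °C to rt
Reagents that add atoms: 3-methylbut-2-enoic acid, CC(C)=CC(O)=O
Why: Steglich esterification acylates the secondary C4 hydroxyl in preference to the tertiary C5 hydroxyl, and carbodiimide activation avoids the base-induced shift of the double bond out of conjugation that the acid chloride can suffer.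

**Step 18**
Reactants: 21 C4 senecioate
Product: 23 C10 aldehyde: 21 with a C5-O-triethylsilyl ether and CH2CHO in place of CH2CH(OMe)2, via lutidinium salt 22 (not isolated)
Conditions: Et3SiOTf (3 equiv), 2,6-lutidine, CH2Cl2, −40 to 0 °C; then H2O
Reagents that add atoms: triethylsilyl trifluoromethanesulfonate, CC[Si](CC)(CC)OS(=O)(=O)C(F)(F)F; water, O
Why: Silyl triflate/2,6-lutidine cleavage of a dimethyl acetal through the N-(1-methoxyalkyl)lutidinium salt 22, hydrolysed to the aldehyde on adding water, while the same reagent silylates the tertiary C5 hydroxyl; the ester and the primary silyl ether are inert to these non-acidic conditions.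

**Step 19**
Reactants: 23 C10 aldehyde
Product: 24 (9E)-enal: C11H2–C10H=C9H–CHO homologue of 23
Conditions: Ph3P=CHCHO, toluene, 80 °C
Reagents that add atoms: (triphenylphosphoranylidene)acetaldehyde, O=CC=P(c1ccccc1)(c1ccccc1)c1ccccc1
Why: Wittig reaction with the stabilised formyl ylide adds C9 and the future hydroxymethyl carbon as an (E)-enal under neutral conditions.

**Step 20**
Reactants: 24 (E)-enal
Product: 25 (Z)-α-iodoenal: 24 iodinated at C9 with iodine cis to C11
Conditions: I2, pyridine, DMAP (cat.), CH2Cl2, rt, dark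
Reagents that add atoms: iodine, II
Why: Amine-mediated α-iodination of an enal (conjugate addition of the amine, iodination of the enolate, elimination) should give the (Z)-iodoenal; the β,β-disubstituted senecioate cannot react this way and no water is present to form iodohydrins.

**Step 21**
Reactants: 25 (Z)-α-iodoenal
Product: 26 (Z)-2-iodoallylic alcohol: CH2OH in place of CHO in 25
Conditions: NaBH4, MeOH/THF, −20 °C
Reagents that add atoms: none
Why: Borohydride 1,2-reduction of the aldehyde leaves the senecioate and the alkenyl iodide untouched.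

**Step 22**
Reactants: 26 (Z)-2-iodoallylic alcohol
Product: 27 tert-butyldimethylsilyl ether of 26
Conditions: TBSCl, imidazole, CH2Cl2, 0 °C to rt
Reagents that add atoms: tert-butyldimethylsilyl chloride, CC(C)(C)[Si](C)(C)Cl
Why: Standard silylation masks the C9 hydroxymethyl group so that only C8 is oxidised later.

**Step 23**
Reactants: 27 tris-silyl ether
Product: 28 C8 primary allylic alcohol: 27 without the C8 triethylsilyl group
Conditions: PPTS (cat.), MeOH/CH2Cl2, 0 °C
Reagents that add atoms: none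
Why: Acid-catalysed methanolysis cleaves the primary triethylsilyl ether well before the primary tert-butyldimethylsilyl ether or the hindered tertiary triethylsilyl ether.

**Step 24**
Reactants: 28 C8 alcohol
Product: 29 cis-enal: C8 aldehyde of 28
Conditions: Dess–Martin periodinane, NaHCO3, CH2Cl2, 0 °C
Reagents that add atoms: none
Why: Buffered Dess–Martin oxidation should preserve the cis C6=C7 geometry, and the C5 silyl ether prevents the enal from closing to a five-membered lactol.

**Step 25**
Reactants: 29 cis-enal iodoalkene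
Product: 31 eleven-membered C8 carbinol (mixture of C8 epimers), via alkenylchromium dichloride 30 (not isolated)
Conditions: CrCl2 (10 equiv), NiCl2 (2 mol % of the chromium salt), DMSO, rt, slow addition, about 2 mM
Reagents that add atoms: none
Why: Nozaki–Hiyama–Kishi reaction: nickel-catalysed formation of the alkenylchromium species with retention of alkene geometry and its addition to the aldehyde closes the ring at C8–C9; three cis alkenes pre-organise the chain, and the new C8 centre is removed in the next step.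

**Step 26**
Reactants: 31 macrocyclic carbinol
Product: 32 bis-silyl ether of the target (C8 ketone)
Conditions: Dess–Martin periodinane, NaHCO3, CH2Cl2, 0 °C to rt
Reagents that add atoms: none
Why: Dess–Martin oxidation of the doubly allylic alcohol gives the cross-conjugated dienone under neutral conditions.

**Step 27**
Reactants: 32 bis-silyl ether
Product: 33 target
Conditions: HF·pyridine, pyridine, THF, 0 °C to rt
Reagents that add atoms: none
Why: Buffered fluoride desilylation removes the primary and the tertiary silyl ether without hydrolysing or migrating the senecioate.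

**Compound list**
1 | geraniol | CC(C)=CCC/C(C)=C/CO | starting material
2 | (2S,3S)-2,3-epoxygeraniol | CC(C)=CCC[C@]1(C)O[C@H]1CO | intermediate
3 | (2S,3S)-2,3-epoxygeranyl tert-butyldimethylsilyl ether | CC(C)=CCC[C@]1(C)O[C@H]1CO[Si](C)(C)C(C)(C)C | intermediate
4 | (S)-2-[(tert-butyldimethylsilyloxy)methyl]-2,6-dimethylhept-5-enal | CC(C)=CCC[C@](CO[Si](C)(C)C(C)(C)C)(C)C=O | intermediate
5 | (R)-tert-butyl[(2-ethynyl-2,6-dimethylhept-5-en-1-yl)oxy]dimethylsilane | CC(C)=CCC[C@](CO[Si](C)(C)C(C)(C)C)(C)C#C | intermediate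
6 | (R)-2-ethynyl-2,6-dimethylhept-5-en-1-ol | CC(C)=CCC[C@](CO)(C)C#C | intermediate
7 | (R)-2-ethynyl-2,6-dimethylhept-5-enal | CC(C)=CCC[C@](C=O)(C)C#C | intermediate
8 | (S)-3-(2-methoxyvinyl)-3,7-dimethyloct-6-en-1-yne (E/Z mixture) | CC(C)=CCC[C@](C=COC)(C)C#C | intermediate
9 | (S)-3-(2,2-dimethoxyethyl)-3,7-dimethyloct-6-en-1-yne | CC(C)=CCC[C@](CC(OC)OC)(C)C#C | intermediate
10 | furfural | O=Cc1ccco1 | starting material
11 | methylzinc acetylide of 9 (not isolated) | CC(C)=CCC[C@](CC(OC)OC)(C)C#C[Zn]C | intermediate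
12 | (1R,4S)-4-(2,2-dimethoxyethyl)-1-(furan-2-yl)-4,8-dimethylnon-7-en-2-yn-1-ol | CC(C)=CCC[C@](CC(OC)OC)(C)C#C[C@@H](O)c1ccco1 | intermediate
13 | (2Z,5R,8S)-8-(2,2-dimethoxyethyl)-5-hydroxy-8,12-dimethyl-4-oxotrideca-2,11-dien-6-ynal (not isolated) | CC(C)=CCC[C@](CC(OC)OC)(C)C#C[C@@H](O)C(=O)/C=C\C=O | intermediate
14 | (2R)-2-[(3S)-3-(2,2-dimethoxyethyl)-3,7-dimethyloct-6-en-1-ynyl]-6-hydroxy-2H-pyran-3(6H)-one (anomeric mixture) | CC(C)=CCC[C@](CC(OC)OC)(C)C#C[C@@H](O1)C(=O)C=CC1O | intermediate
15 | (2S,6R)-6-[(3S)-3-(2,2-dimethoxyethyl)-3,7-dimethyloct-6-en-1-ynyl]-5-oxo-5,6-dihydro-2H-pyran-2-yl 2-methylpropanoate (2,6-cis anomer) | CC(C)=CCC[C@](CC(OC)OC)(C)C#C[C@@H](O1)C(=O)C=C[C@@H]1OC(=O)C(C)C | intermediate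
16 | (2S,5R,6R)-6-[(3S)-3-(2,2-dimethoxyethyl)-3,7-dimethyloct-6-en-1-ynyl]-5-hydroxy-5-methyl-5,6-dihydro-2H-pyran-2-yl 2-methylpropanoate | CC(C)=CCC[C@](CC(OC)OC)(C)C#C[C@@H](O1)[C@](C)(O)C=C[C@@H]1OC(=O)C(C)C | intermediate
17 | (2S,5R,6R)-6-[(1Z,3S)-3-(2,2-dimethoxyethyl)-3,7-dimethylocta-1,6-dienyl]-5-hydroxy-5-methyl-5,6-dihydro-2H-pyran-2-yl 2-methylpropanoate | CC(C)=CCC[C@](CC(OC)OC)(C)/C=C\[C@@H](O1)[C@](C)(O)C=C[C@@H]1OC(=O)C(C)C | intermediate
18 | (2R,3R)-2-[(1Z,3S)-3-(2,2-dimethoxyethyl)-3,7-dimethylocta-1,6-dienyl]-3-methyl-3,6-dihydro-2H-pyran-3,6-diol (anomeric mixture) | CC(C)=CCC[C@](CC(OC)OC)(C)/C=C\[C@@H](O1)[C@](C)(O)C=CC1O | intermediate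
19 | (2Z,4R,5R,6Z,8S)-8-(2,2-dimethoxyethyl)-4,8,12-trimethyltrideca-2,6,11-triene-1,4,5-triol | CC(C)=CCC[C@](CC(OC)OC)(C)/C=C\[C@@H](O)[C@](C)(O)/C=C\CO | intermediate
20 | C8-O-triethylsilyl ether of 19 | CC(C)=CCC[C@](CC(OC)OC)(C)/C=C\[C@@H](O)[C@](C)(O)/C=C\CO[Si](CC)(CC)CC | intermediate
21 | C4 senecioate of 20 | CC(C)=CCC[C@](CC(OC)OC)(C)/C=C\[C@@H](OC(=O)C=C(C)C)[C@](C)(O)/C=C\CO[Si](CC)(CC)CC | intermediate
22 | C10 N-(1-methoxyalkyl)-2,6-lutidinium triflate with C5-O-triethylsilyl ether (C10 epimers, not isolated) | CC(C)=CCC[C@](CC(OC)[n+]1c(C)cccc1C)(C)/C=C\[C@@H](OC(=O)C=C(C)C)[C@](C)(O[Si](CC)(CC)CC)/C=C\CO[Si](CC)(CC)CC.[O-]S(=O)(=O)C(F)(F)F | intermediate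
23 | C10 aldehyde with C4 senecioate and C5, C8 triethylsilyl ethers | CC(C)=CCC[C@](CC=O)(C)/C=C\[C@@H](OC(=O)C=C(C)C)[C@](C)(O[Si](CC)(CC)CC)/C=C\CO[Si](CC)(CC)CC | intermediate
24 | (9E)-enal homologue of 23 | CC(C)=CCC[C@](C/C=C/C=O)(C)/C=C\[C@@H](OC(=O)C=C(C)C)[C@](C)(O[Si](CC)(CC)CC)/C=C\CO[Si](CC)(CC)CC | intermediate
25 | (Z)-C9-iodoenal | CC(C)=CCC[C@](C/C=C(\I)C=O)(C)/C=C\[C@@H](OC(=O)C=C(C)C)[C@](C)(O[Si](CC)(CC)CC)/C=C\CO[Si](CC)(CC)CC | intermediate
26 | (Z)-2-iodoallylic alcohol | CC(C)=CCC[C@](C/C=C(\I)CO)(C)/C=C\[C@@H](OC(=O)C=C(C)C)[C@](C)(O[Si](CC)(CC)CC)/C=C\CO[Si](CC)(CC)CC | intermediate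
27 | tert-butyldimethylsilyl ether of 26 | CC(C)=CCC[C@](C/C=C(\I)CO[Si](C)(C)C(C)(C)C)(C)/C=C\[C@@H](OC(=O)C=C(C)C)[C@](C)(O[Si](CC)(CC)CC)/C=C\CO[Si](CC)(CC)CC | intermediate
28 | C8 primary allylic alcohol | CC(C)=CCC[C@](C/C=C(\I)CO[Si](C)(C)C(C)(C)C)(C)/C=C\[C@@H](OC(=O)C=C(C)C)[C@](C)(O[Si](CC)(CC)CC)/C=C\CO | intermediate
29 | cis-enal (C8 aldehyde) with (Z)-C9 iodoalkene | CC(C)=CCC[C@](C/C=C(\I)CO[Si](C)(C)C(C)(C)C)(C)/C=C\[C@@H](OC(=O)C=C(C)C)[C@](C)(O[Si](CC)(CC)CC)/C=C\C=O | intermediate
30 | C9 alkenylchromium dichloride of 29 (not isolated) | CC(C)=CCC[C@](C/C=C(\[Cr](Cl)Cl)CO[Si](C)(C)C(C)(C)C)(C)/C=C\[C@@H](OC(=O)C=C(C)C)[C@](C)(O[Si](CC)(CC)CC)/C=C\C=O | intermediate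
31 | eleven-membered C8 carbinol (C8 epimers), C5-O-TES, C9-CH2-O-TBS | CC(C)=CCC[C@]1(C)/C=C\[C@@H](OC(=O)C=C(C)C)[C@](C)(O[Si](CC)(CC)CC)/C=C\C(O)/C(CO[Si](C)(C)C(C)(C)C)=C\C1 | intermediate
32 | bis-silyl ether of the target (C8 ketone) | CC(C)=CCC[C@]1(C)/C=C\[C@@H](OC(=O)C=C(C)C)[C@](C)(O[Si](CC)(CC)CC)/C=C\C(=O)/C(CO[Si](C)(C)C(C)(C)C)=C\C1 | intermediate
33 | (1S,2Z,4R,5R,6Z,9Z)-5-hydroxy-9-(hydroxymethyl)-1,5-dimethyl-1-(4-methylpent-3-enyl)-8-oxocycloundeca-2,6,9-trien-4-yl 3-methylbut-2-enoate | CC(C)=CCC[C@]1(C)/C=C\[C@@H](OC(=O)C=C(C)C)[C@](C)(O)/C=C\C(=O)/C(CO)=C\C1 | target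

**Step count and risks**
Total steps: 27. Longest linear sequence: 27 steps (geraniol to the target; furfural enters at step 9).

Step 25, closure of the eleven-membered ring. What may go wrong is intermolecular coupling to oligomers in competition with closure of a strained medium ring, and cis-to-trans isomerisation of the enal before it is captured. The fallback sets out from 29 and comes back at 32, forming the C8–C9 bond at the ketone level by a palladium-catalysed thioester–stannane ketone synthesis (Liebeskind–Srogl type). Aldehyde 29 is oxidised (NaClO2, NaH2PO4, 2-methyl-2-butene, tBuOH/H2O) to the (Z)-enoic acid F1. The acid is converted (EtSH, DCC, DMAP cat., CH2Cl2, 0 °C) into the S-ethyl thioester F2. The alkenyl iodide is exchanged for tin (Me3SnSnMe3, Pd(PPh3)4, toluene, 60 °C) to give the alkenylstannane F3. Cyclisation under high dilution (Pd2(dba)3, tri(2-furyl)phosphine, CuTC (monovalent copper thiophene-2-carboxylate), THF, 50 °C) should give dienone 32 with retention of the alkene geometry, so that the C8 carbinol and step 26 are bypassed.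

Step 12, methyl addition at C5. What may go wrong is enolisation at C4 next to the ketone with loss of configuration, attack from the wrong face if the two ring substituents do not reinforce each other, or competing attack of the organometallic reagent on the anomeric ester. The fallback sets out from 15 and comes back at 20, setting C5 under reagent control after the pyran is opened, so that neither a carbon nucleophile nor the anomeric configuration is involved. The ketone of 15 is methylenated (Ph3P=CH2, THF, −78 to 0 °C) to the 3-methylene pyranyl ester F4. Semihydrogenation as in step 13 gives the cis-alkene F5. Methanolysis as in step 14 gives the lactol F6, and NaBH4 reduction as in step 15 gives the dienediol F7. Silylation of the primary hydroxyl as in step 16 gives the mono-silyl ether F8. Sharpless epoxidation of the 1,1-disubstituted alkene directed by the C4 carbinol (Ti(OiPr)4, D-(−)-diisopropyl tartrate, tBuOOH, 4 Å MS, CH2Cl2, −20 °C; this tartrate is the matched one for the 4R carbinol) gives the epoxy alcohol F9. Hydride opening at the CH2 terminus (LiAlH4, Et2O, −20 °C) gives diol 20 with the tertiary C5 carbinol in the required configuration.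

Step 11, catalyst-controlled anomeric acylation. What may go wrong is that the catalyst fails to override the inherent preference of the lactol for acylation as the 2,6-trans anomer, or that the amine base epimerises C4 through enolisation of the alkynyl ketone while the anomers equilibrate. The fallback sets out from 14 and comes back at 18; it replaces catalyst control by separation and recycling of an anomeric silyl acetal, which also keeps an ester away from the methyl nucleophile. Lactol 14 is silylated (TBSCl, imidazole, CH2Cl2, 0 °C) to the 2,6-cis silyl acetal F10 and the 2,6-trans silyl acetal F11, which should be separable by chromatography; F11 is returned to 14 (Bu4NF, AcOH, THF, 0 °C) and resubmitted. Methyl addition to F10 as in step 12 gives the tertiary carbinol F12, semihydrogenation as in step 13 gives the cis-alkene F13, and buffered desilylation (Bu4NF, AcOH, THF, 0 °C) gives lactol 18.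

**Further compounds**
F1 | step 25 | (Z)-enoic acid from 29 (C8 carboxylic acid, C9 iodoalkene) | CC(C)=CCC[C@](C/C=C(\I)CO[Si](C)(C)C(C)(C)C)(C)/C=C\[C@@H](OC(=O)C=C(C)C)[C@](C)(O[Si](CC)(CC)CC)/C=C\C(O)=O
F2 | step 25 | S-ethyl thioester of F1 | CC(C)=CCC[C@](C/C=C(\I)CO[Si](C)(C)C(C)(C)C)(C)/C=C\[C@@H](OC(=O)C=C(C)C)[C@](C)(O[Si](CC)(CC)CC)/C=C\C(=O)SCC
F3 | step 25 | C9 trimethylstannyl alkene S-ethyl thioester | CC(C)=CCC[C@](C/C=C(\[Sn](C)(C)C)CO[Si](C)(C)C(C)(C)C)(C)/C=C\[C@@H](OC(=O)C=C(C)C)[C@](C)(O[Si](CC)(CC)CC)/C=C\C(=O)SCC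
F4 | step 12 | 3-methylene pyranyl 2-methylpropanoate from 15 | CC(C)=CCC[C@](CC(OC)OC)(C)C#C[C@@H](O1)C(=C)C=C[C@@H]1OC(=O)C(C)C
F5 | step 12 | cis-alkenyl 3-methylene pyranyl 2-methylpropanoate | CC(C)=CCC[C@](CC(OC)OC)(C)/C=C\[C@@H](O1)C(=C)C=C[C@@H]1OC(=O)C(C)C
F6 | step 12 | 3-methylene lactol (anomeric mixture) | CC(C)=CCC[C@](CC(OC)OC)(C)/C=C\[C@@H](O1)C(=C)C=CC1O
F7 | step 12 | dienediol with C5 exocyclic methylene (C4 and C8 hydroxyls) | CC(C)=CCC[C@](CC(OC)OC)(C)/C=C\[C@@H](O)C(=C)/C=C\CO
F8 | step 12 | C8-O-triethylsilyl ether of F7 | CC(C)=CCC[C@](CC(OC)OC)(C)/C=C\[C@@H](O)C(=C)/C=C\CO[Si](CC)(CC)CC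
F9 | step 12 | C5 spiro-epoxide (2,2-disubstituted oxirane) with free C4 hydroxyl | CC(C)=CCC[C@](CC(OC)OC)(C)/C=C\[C@@H](O)[C@@]1(CO1)/C=C\CO[Si](CC)(CC)CC
F10 | step 11 | (2R,6S)-6-(tert-butyldimethylsilyloxy)-2-[(3S)-3-(2,2-dimethoxyethyl)-3,7-dimethyloct-6-en-1-ynyl]-2H-pyran-3(6H)-one (2,6-cis silyl acetal) | CC(C)=CCC[C@](CC(OC)OC)(C)C#C[C@@H](O1)C(=O)C=C[C@@H]1O[Si](C)(C)C(C)(C)C
F11 | step 11 | (2R,6R)-6-(tert-butyldimethylsilyloxy)-2-[(3S)-3-(2,2-dimethoxyethyl)-3,7-dimethyloct-6-en-1-ynyl]-2H-pyran-3(6H)-one (2,6-trans silyl acetal, recycled) | CC(C)=CCC[C@](CC(OC)OC)(C)C#C[C@@H](O1)C(=O)C=C[C@H]1O[Si](C)(C)C(C)(C)C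
F12 | step 11 | (2R,3R,6S)-6-(tert-butyldimethylsilyloxy)-2-[(3S)-3-(2,2-dimethoxyethyl)-3,7-dimethyloct-6-en-1-ynyl]-3-methyl-3,6-dihydro-2H-pyran-3-ol | CC(C)=CCC[C@](CC(OC)OC)(C)C#C[C@@H](O1)[C@](C)(O)C=C[C@@H]1O[Si](C)(C)C(C)(C)C
F13 | step 11 | (2R,3R,6S)-6-(tert-butyldimethylsilyloxy)-2-[(1Z,3S)-3-(2,2-dimethoxyethyl)-3,7-dimethylocta-1,6-dienyl]-3-methyl-3,6-dihydro-2H-pyran-3-ol | CC(C)=CCC[C@](CC(OC)OC)(C)/C=C\[C@@H](O1)[C@](C)(O)C=C[C@@H]1O[Si](C)(C)C(C)(C)C
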